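**Assumption:** (R)-2-methylbutanoic acid is bought as the single enantiomer. The bicycle is numbered as a 1-benzofuran (O1, C2, C3, C3a, C4, C5, C6, C7, C7a). In this numbering the target is (2R,3aS), with an (S) carbinol carbon and an (R) acyl side chain, and the prenyl group is cis to the C2 side chain.

## Retrosynthetic overview

1. Target 14 ⇒ epoxy 1,3-diketone 8 + 2,2-dimethylmalonyl dichloride 9, joined in one flask: 5-exo epoxide opening closes the oxolane ring, then a [3+3] double C-acylation closes the carbocycle and sets C3a.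
2. 8 ⇒ γ-alkylation of the dianion of 1,3-diketone 7 with epoxy iodide 3.
3. 7 ⇒ Claisen acylation of 6-methylhept-5-en-2-one 5 (carries the prenyl group) with (R)-2-methylbutanoyl chloride 6.
4. 3 ⇒ Sharpless epoxidation of geraniol 1 (sets C2 and the carbinol carbon), then iodination.
5. Ring order: oxolane ring first, six-membered carbocycle second, both in the last step.

## Route

Step 1
Reactants: 1 geraniol
Product: 2 [(2S,3S)-3-methyl-3-(4-methylpent-3-en-1-yl)oxiran-2-yl]methanol
Conditions: Ti(OiPr)4 (5 mol%), L-(+)-diethyl tartrate (7.5 mol%), t-BuOOH (1.5 equiv), 4 Å MS, CH2Cl2, −20 °C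
Reagents that add atoms: tert-butyl hydroperoxide, CC(C)(C)OO
Why: Katsuki–Sharpless asymmetric epoxidation: the Ti–tartrate catalyst epoxidizes only the allylic-alcohol alkene, and L-(+)-tartrate gives the (2S,3S) epoxide (about 90–95% ee), which encodes the future ring O–CH carbon (after inversion) and the tertiary carbinol carbon (retained).

Step 2
Reactants: 2 [(2S,3S)-3-methyl-3-(4-methylpent-3-en-1-yl)oxiran-2-yl]methanol
Product: 3 (2S,3R)-3-(iodomethyl)-2-methyl-2-(4-methylpent-3-en-1-yl)oxirane
Conditions: I2, PPh3, imidazole, CH2Cl2, 0 °C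
Reagents that add atoms: iodine, II
Why: Appel-type iodination replaces the activated primary oxygen by iodide in an SN2 reaction at CH2, so neither epoxide carbon is touched (the descriptor changes only because CH2I outranks the ring carbon) and the cold, buffered medium spares the epoxide and the alkene.

Step 3
Reactants: 4 (2R)-2-methylbutanoic acid, 5 6-methylhept-5-en-2-one
Product: 7 (3R)-3,10-dimethylundec-9-ene-4,6-dione, via acid chloride 6 (not isolated)
Conditions: 4, (COCl)2, DMF (cat.), CH2Cl2, 0 → 23 °C, concentrate; add to 5 (2.1 equiv)/LiN(iPr)2 (2.1 equiv), THF, −78 °C; 1 M HCl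
Reagents that add atoms: none
Why: Crossed Claisen acylation: LiN(iPr)2 at −78 °C takes the methyl proton of 5 (kinetic enolate), which is C-acylated by the acid chloride faster than it can deprotonate it to a ketene, so the (R) centre is kept, and the second equivalent of enolate absorbs the acidic diketone proton.

Step 4
Reactants: 7 (3R)-3,10-dimethylundec-9-ene-4,6-dione, 3 (2S,3R)-3-(iodomethyl)-2-methyl-2-(4-methylpent-3-en-1-yl)oxirane
Product: 8 (3R)-3,10-dimethyl-7-{[(2S,3S)-3-methyl-3-(4-methylpent-3-en-1-yl)oxiran-2-yl]methyl}undec-9-ene-4,6-dione (both C7 epimers)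
Conditions: LiN(iPr)2 (2.05 equiv), THF, −78 → −20 °C; 3 (1.0 equiv), −78 → −30 °C; AcOH, −78 °C
Reagents that add atoms: none
Why: Hauser-type γ-alkylation of a 1,3-diketone dianion: the second deprotonation occurs at the less hindered CH2 rather than at the stereogenic CH(Me)Et, the terminal carbanion displaces the primary iodide (SN2) while the trisubstituted epoxide survives the cold quench, and the new C7 centre is an inconsequential mixture because it becomes sp2 in step 5.

Step 5
Reactants: 8 (3R)-3,10-dimethyl-7-{[(2S,3S)-3-methyl-3-(4-methylpent-3-en-1-yl)oxiran-2-yl]methyl}undec-9-ene-4,6-dione, 9 2,2-dimethylpropanedioyl dichloride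
Product: 14 (2R,3aS)-2-[(2S)-2-hydroxy-6-methylhept-5-en-2-yl]-5,5-dimethyl-7-[(2R)-2-methylbutanoyl]-3a-(3-methylbut-2-en-1-yl)-3,3a-dihydro-1-benzofuran-4,6(2H,5H)-dione (the target), via hydroxy alkylidene-oxolane 10 (not isolated), via bis-silyl dienol ether 11 (not isolated), via acid chloride 12 (not isolated), via silyl ether 13 (not isolated)
Conditions: LiN(SiMe3)2 (1.05 equiv), THF, −78 → 40 °C; −78 °C, Me3SiCl (2.4 equiv), LiN(SiMe3)2 (1.15 equiv), → 0 °C; switch solvent to CH2Cl2; slow addition to 9 (1.2 equiv), 2,6-di-tert-butyl-4-methylpyridine (1.5 equiv), Me3SiOTf (0.2 equiv), −78 → 23 °C; 1 M HCl, THF, 0 °C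
Reagents that add atoms: none
Why: Proposed new method: the Li diketonate oxygen opens the epoxide 5-exo-tet at the secondary carbon with inversion (C-attack would be a disfavoured 5-enolendo closure), giving the (2R)-oxolane 10 with the carbinol carbon retained as (S); γ-deprotonation of the ring CH held syn to the carbonyl in the (E)-alkylidene, with silylation of both oxygens, gives the 1-silyloxy-3-alkoxy diene 11; its two nucleophilic carbons are then C-acylated by the diacid chloride, at C3a in a vinylogous Mukaiyama acylation on the face anti to the bulky C2 side chain (so prenyl ends up cis to it, 3aS) and at C7 by six-membered closure of the vinylogous ester onto the tethered acid chloride, either order converging on 13; the closest known reactions are the domino C,O-cyclodialkylation of 1,3-dicarbonyl dianions with epihalohydrins to 2-alkylidene-oxolanes, the Effenberger cyclization of enol ethers with malonyl dichloride, and [3+3] cyclizations of 1,3-bis(silyloxy)dienes, with the facial bias modelled on trans-selective alkylation of γ-substituted butyrolactone enolates.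

## Compound list

1 | geraniol, (2E)-3,7-dimethylocta-2,6-dien-1-ol | CC(C)=CCC/C(C)=C/CO | starting material
2 | [(2S,3S)-3-methyl-3-(4-methylpent-3-en-1-yl)oxiran-2-yl]methanol | OC[C@@H]1O[C@@]1(C)CCC=C(C)C | intermediate
3 | (2S,3R)-3-(iodomethyl)-2-methyl-2-(4-methylpent-3-en-1-yl)oxirane | IC[C@@H]1O[C@@]1(C)CCC=C(C)C | intermediate
4 | (2R)-2-methylbutanoic acid | CC[C@@H](C)C(=O)O | starting material
5 | 6-methylhept-5-en-2-one | CC(=O)CCC=C(C)C | starting material
6 | (2R)-2-methylbutanoyl chloride | CC[C@@H](C)C(=O)Cl | intermediate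
7 | (3R)-3,10-dimethylundec-9-ene-4,6-dione | CC[C@@H](C)C(=O)CC(=O)CCC=C(C)C | intermediate
8 | (3R)-3,10-dimethyl-7-{[(2S,3S)-3-methyl-3-(4-methylpent-3-en-1-yl)oxiran-2-yl]methyl}undec-9-ene-4,6-dione, both C7 epimers | CC[C@@H](C)C(=O)CC(=O)C(CC=C(C)C)C[C@@H]1O[C@@]1(C)CCC=C(C)C | intermediate
9 | 2,2-dimethylpropanedioyl dichloride (dimethylmalonyl dichloride) | CC(C)(C(=O)Cl)C(=O)Cl | starting material
10 | (3R)-1-{(5R)-5-[(2S)-2-hydroxy-6-methylhept-5-en-2-yl]-3-(3-methylbut-2-en-1-yl)oxolan-2-ylidene}-3-methylpentan-2-one, formed as its Li salt, both oxolane C3 epimers | CC[C@@H](C)C(=O)C=C1O[C@@H]([C@@](C)(O)CCC=C(C)C)CC1CC=C(C)C | intermediate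
11 | (5R)-2-[(3R)-3-methyl-2-(trimethylsilyloxy)pent-1-en-1-yl]-3-(3-methylbut-2-en-1-yl)-5-[(2S)-6-methyl-2-(trimethylsilyloxy)hept-5-en-2-yl]-4,5-dihydrofuran | CC[C@@H](C)C(O[Si](C)(C)C)=CC1=C(CC=C(C)C)C[C@H]([C@@](C)(O[Si](C)(C)C)CCC=C(C)C)O1 | intermediate
12 | 3-{(3S,5R)-2-[(3R)-3-methyl-2-oxopentylidene]-3-(3-methylbut-2-en-1-yl)-5-[(2S)-6-methyl-2-(trimethylsilyloxy)hept-5-en-2-yl]oxolan-3-yl}-2,2-dimethyl-3-oxopropanoyl chloride | CC[C@@H](C)C(=O)C=C1O[C@@H]([C@@](C)(O[Si](C)(C)C)CCC=C(C)C)C[C@]1(CC=C(C)C)C(=O)C(C)(C)C(=O)Cl | intermediate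
13 | (2R,3aS)-5,5-dimethyl-7-[(2R)-2-methylbutanoyl]-3a-(3-methylbut-2-en-1-yl)-2-[(2S)-6-methyl-2-(trimethylsilyloxy)hept-5-en-2-yl]-3,3a-dihydro-1-benzofuran-4,6(2H,5H)-dione | CC[C@@H](C)C(=O)C1=C2O[C@@H]([C@@](C)(O[Si](C)(C)C)CCC=C(C)C)C[C@]2(CC=C(C)C)C(=O)C(C)(C)C1=O | intermediate
14 | (2R,3aS)-2-[(2S)-2-hydroxy-6-methylhept-5-en-2-yl]-5,5-dimethyl-7-[(2R)-2-methylbutanoyl]-3a-(3-methylbut-2-en-1-yl)-3,3a-dihydro-1-benzofuran-4,6(2H,5H)-dione | CC[C@@H](C)C(=O)C1=C2O[C@@H]([C@@](C)(O)CCC=C(C)C)C[C@]2(CC=C(C)C)C(=O)C(C)(C)C1=O | target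

## Step count and risks

Total step count: 5. Longest linear sequence: 4 steps (1 → 2 → 3 → 8 → 14); the other branch (4 and 5 → 7 → 8 → 14) is 3 steps.

**Most likely to fail, 1: step 5.** The second base must take the ring γ-proton and not the α′-proton of the (R)-2-methylbutanoyl group, which would epimerize that centre or silylate the wrong side. The C3a–C4 bond joins two fully substituted carbons. The diacid chloride can also bridge two dienes, and a 6-endo epoxide opening would give a pyran. Fallback, setting out from 8 and coming back at 14: close only the oxolane with K2CO3 in MeOH at 23 °C and isolate 10. Protect it with Et3SiOTf and 2,6-lutidine in CH2Cl2 at −78 °C as the triethylsilyl ether F1. Then run the annulation from the acid side, with no enolate at any point: 9, AgOTf and 2,6-di-tert-butyl-4-methylpyridine in CH2Cl2 from −40 to 23 °C, where the acyl triflate acylates C7 of the vinylogous ester and then C3a through the endocyclic enol-ether tautomer. This gives the silyl-protected bicycle F2, and HF·pyridine in THF returns 14.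

**Most likely to fail, 2: step 4.** The dianion may also form at the stereogenic CH(Me)Et, which erodes the (R) centre and gives a regioisomer. The epoxy iodide is fragile, and the product may cyclize before isolation. Fallback, setting out from 3 and coming back at 8, with the acyl group put on last so that no dianion is ever formed next to the stereocentre: alkylate allyl acetoacetate with prenyl bromide (K2CO3, acetone) to allyl 2-acetyl-5-methylhex-4-enoate F3. Alkylate its Na enolate (NaH, DMF) with 3 to the epoxy keto ester F4. Remove the ester by deallylative decarboxylation (Pd(OAc)2, PPh3, HCO2H, Et3N, THF) to the epoxy ketone F5. Take the kinetic methyl enolate of F5 (LiN(iPr)2, THF, −78 °C) and acylate it with 6 to reach 8.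

**Most likely to fail, 3: step 3.** The acid chloride may racemize through its ketene, the enolate may be O-acylated, and some internal enolate of 5 gives a regioisomer. Fallback, setting out from 4 and coming back at 7, a decarboxylative Claisen under nearly neutral conditions: prenylate the dianion of methyl acetoacetate (NaH, then n-BuLi, THF, 0 °C; prenyl bromide) to methyl 7-methyl-3-oxooct-6-enoate F6. Saponify cold (LiOH, THF/H2O, 0 °C) to 7-methyl-3-oxooct-6-enoic acid F7. Activate 4 with 1,1'-carbonyldiimidazole to the acyl imidazolide F8. Combine F7 and F8 with MgCl2 and Et3N in MeCN; C-acylation of the Mg chelate followed by loss of CO2 gives 7.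

Further compounds
F1 | step 5 | (3R)-3-methyl-1-{(5R)-3-(3-methylbut-2-en-1-yl)-5-[(2S)-6-methyl-2-(triethylsilyloxy)hept-5-en-2-yl]oxolan-2-ylidene}pentan-2-one | CC[C@@H](C)C(=O)C=C1O[C@@H]([C@@](C)(O[Si](CC)(CC)CC)CCC=C(C)C)CC1CC=C(C)C
F2 | step 5 | (2R,3aS)-5,5-dimethyl-7-[(2R)-2-methylbutanoyl]-3a-(3-methylbut-2-en-1-yl)-2-[(2S)-6-methyl-2-(triethylsilyloxy)hept-5-en-2-yl]-3,3a-dihydro-1-benzofuran-4,6(2H,5H)-dione | CC[C@@H](C)C(=O)C1=C2O[C@@H]([C@@](C)(O[Si](CC)(CC)CC)CCC=C(C)C)C[C@]2(CC=C(C)C)C(=O)C(C)(C)C1=O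
F3 | step 4 | allyl 2-acetyl-5-methylhex-4-enoate | CC(=O)C(CC=C(C)C)C(=O)OCC=C
F4 | step 4 | allyl 2-acetyl-5-methyl-2-{[(2S,3S)-3-methyl-3-(4-methylpent-3-en-1-yl)oxiran-2-yl]methyl}hex-4-enoate | CC(=O)C(CC=C(C)C)(C[C@@H]1O[C@@]1(C)CCC=C(C)C)C(=O)OCC=C
F5 | step 4 | 6-methyl-3-{[(2S,3S)-3-methyl-3-(4-methylpent-3-en-1-yl)oxiran-2-yl]methyl}hept-5-en-2-one | CC(=O)C(CC=C(C)C)C[C@@H]1O[C@@]1(C)CCC=C(C)C
F6 | step 3 | methyl 7-methyl-3-oxooct-6-enoate | COC(=O)CC(=O)CCC=C(C)C
F7 | step 3 | 7-methyl-3-oxooct-6-enoic acid | OC(=O)CC(=O)CCC=C(C)C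
F8 | step 3 | (2R)-1-(1H-imidazol-1-yl)-2-methylbutan-1-one | CC[C@@H](C)C(=O)n1ccnc1
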